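The skeleton is cut at the C10–C11 single bond of the polyene (carotenoid numbering). The C8 ketone makes C10 the β-carbon of an enone, so a C10 iodide is a vinylogous acyl iodide that should enter a neutral Stille alkenyl–alkenyl coupling at room temperature. The last step joins two complete, unprotected halves: the (E)-β-iodoenone 15, which holds ring A (3-hydroxy-β ring), C7, the C8 ketone and the C19 octenoate, and the all-E heptaenylstannane 28, which holds ring B (3-hydroxy-ε ring). One operation completes the octaenone chromophore, carries both alkene geometries over with retention and gives the target itself. The geometry of 15 comes from a β-iodo Morita–Baylis–Hillman reaction.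

Key step: step 15

Remark: carotenoid numbering is used throughout. Ring A is C1–C6, the chain runs C7–C15 and C15'–C7', ring B is C1'–C6', and C19 is the oxygen-bearing carbon on C9.
Remark: enantiopure (4R,6R)-actinol 1 and (R)-α-ionone 16 are assumed to be purchasable.

**Iodide half (steps 1–7)**

Step 1
Reactants: 1 (4R,6R)-4-hydroxy-2,2,6-trimethylcyclohexan-1-one (actinol)
Product: 2 (4R,6R)-2,2,6-trimethyl-4-(triethylsilyloxy)cyclohexan-1-one
Conditions: Et3SiCl, imidazole, CH2Cl2, 0 °C → rt
Reagents that add atoms: chlorotriethylsilane CC[Si](Cl)(CC)CC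
Why: Silyl ether protection of the only hydroxyl group, with the labile triethylsilyl group chosen because the acid of step 3 removes it without a step of its own.

Step 2
Reactants: 2 silyl ether of actinol
Product: 4 (4R)-2,6,6-trimethyl-4-(triethylsilyloxy)cyclohex-1-en-1-yl trifluoromethanesulfonate, via lithium enolate 3 (not isolated)
Conditions: LiN(i-Pr)2, THF, −78 °C; PhNTf2, −78 °C → rt
Reagents that add atoms: N-phenylbis(trifluoromethanesulfonimide) O=S(=O)(N(c1ccccc1)S(=O)(=O)C(F)(F)F)C(F)(F)F
Why: Only one α-carbon of the ketone carries hydrogen, so enolisation and O-sulfonylation (enol triflate formation) can give a single regioisomer, which erases the methyl-bearing stereocentre and keeps the carbinol centre that becomes C3.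

Step 3
Reactants: 4 enol triflate; 5 (E)-2-(2-ethoxyethenyl)-4,4,5,5-tetramethyl-1,3,2-dioxaborolane
Product: 7 2-[(4R)-4-hydroxy-2,6,6-trimethylcyclohex-1-en-1-yl]acetaldehyde, via dienol ether 6 (not isolated)
Conditions: Pd(dppf)Cl2 (5 mol %), K3PO4, dioxane/H2O, 80 °C; then 1 M HCl, THF, rt
Reagents that add atoms: water O
Why: Suzuki–Miyaura coupling of the hindered tetrasubstituted enol triflate installs C7 and C8 as an enol ether, kinetic protonation at C7 of the twisted dienol ether in dilute acid should release the β,γ-unsaturated aldehyde, and the same acid cleaves the triethylsilyl ether.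

Step 4
Reactants: 7 hydroxy aldehyde; 8 methyl propiolate
Product: 10 methyl (2Z)-2-{1-hydroxy-2-[(4R)-4-hydroxy-2,6,6-trimethylcyclohex-1-en-1-yl]ethyl}-3-iodoprop-2-enoate (both C8 epimers), via iodoallenolate 9 (not isolated)
Conditions: MgI2 (2 equiv), CH2Cl2, 0 °C; aq. NH4Cl
Reagents that add atoms: magnesium diiodide [Mg+2].[I-].[I-]
Why: In this β-iodo Morita–Baylis–Hillman reaction iodide adds to the propiolate, and the allenolate 9 attacks the aldehyde from the side away from iodine, so iodine ends cis to the ester carbon (future C19) and trans to C8 as C9=C10 of the target requires, while the C8 carbinol centre forms as a mixture that step 7 erases.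

Step 5
Reactants: 10 β-iodo ester
Product: 11 (2E)-4-[(4R)-4-hydroxy-2,6,6-trimethylcyclohex-1-en-1-yl]-2-(iodomethylidene)butane-1,3-diol (both C8 epimers)
Conditions: i-Bu2AlH (5 equiv), CH2Cl2, −78 → −20 °C; aq. KNaC4H4O6
Reagents that add atoms: none
Why: 1,2-Reduction of the unsaturated ester by the aluminium hydride at low temperature should give the allylic alcohol C19 and leave the alkenyl iodide and its geometry untouched.

Step 6
Reactants: 11 triol; 12 (E)-oct-2-enoic acid
Product: 14 (2E)-3-hydroxy-4-[(4R)-4-hydroxy-2,6,6-trimethylcyclohex-1-en-1-yl]-2-(iodomethylidene)butyl (2E)-oct-2-enoate (both C8 epimers), via O-acylisourea 13 (not isolated)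
Conditions: 12 (1.0 equiv), dicyclohexylcarbodiimide, DMAP (10 mol %), CH2Cl2, −20 → 0 °C
Reagents that add atoms: none
Why: Steglich esterification with one equivalent of acid at low temperature should acylate the unhindered primary allylic C19 hydroxyl much faster than the two secondary hydroxyls.

Step 7
Reactants: 14 monoester
Product: 15 (2E)-4-[(4R)-4-hydroxy-2,6,6-trimethylcyclohex-1-en-1-yl]-2-(iodomethylidene)-3-oxobutyl (2E)-oct-2-enoate
Conditions: activated MnO2 (20 equiv), CH2Cl2, rt, dark
Reagents that add atoms: none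
Why: MnO2 oxidises allylic alcohols selectively, so the C8 carbinol next to C9=C10 should go to the ketone while the homoallylic C3 hydroxyl of ring A stays.

**Stannane half (steps 8–14)**

Step 8
Reactants: 16 (R)-α-ionone, (3E)-4-[(1R)-2,6,6-trimethylcyclohex-2-en-1-yl]but-3-en-2-one
Product: 17 (1E)-3-methyl-1-[(1R)-2,6,6-trimethylcyclohex-2-en-1-yl]penta-1,4-dien-3-ol (both C9' epimers)
Conditions: vinylmagnesium bromide, THF, −30 → 0 °C; H2O
Reagents that add atoms: vinylmagnesium bromide C=C[Mg]Br
Why: 1,2-Addition of the vinyl Grignard reagent to the methyl ketone adds C10' and C11' without touching C6', and the C9' carbinol centre forms as a mixture that step 11 erases.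

Step 9
Reactants: 17 vinyl carbinol
Product: 18 (4R)-4-[(1E)-3-hydroxy-3-methylpenta-1,4-dien-1-yl]-3,5,5-trimethylcyclohex-2-en-1-one (both C9' epimers)
Conditions: Rh2(cap)4 (dirhodium tetracaprolactamate, 1 mol %), t-BuOOH (70 % aq., 5 equiv), K2CO3 (0.5 equiv), CH2Cl2, rt
Reagents that add atoms: tert-butyl hydroperoxide CC(C)(C)OO
Why: Radical allylic oxidation by tert-butylperoxyl radicals should attack the ring methylene C3', because the C6'–H bond lies near the plane of the ring alkene behind the geminal methyl groups and C9' carries no hydrogen.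

Step 10
Reactants: 18 ring enone
Product: 19 (1R,4R)-4-[(1E)-3-hydroxy-3-methylpenta-1,4-dien-1-yl]-3,5,5-trimethylcyclohex-2-en-1-ol (both C9' epimers)
Conditions: K[HB(s-Bu)3] (2.5 equiv), THF, −78 °C; H2O
Reagents that add atoms: none
Why: In this substrate-controlled 1,2-reduction the bulky borohydride should attack the enone carbonyl from the face opposite the axial C1' methyl group, which is the face of the pseudoaxial C6' side chain, so the new hydroxyl ends trans to the side chain (3'R).

Step 11
Reactants: 19 diol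
Product: 20 [(2E,4E)-5-[(1R,4R)-4-hydroxy-2,6,6-trimethylcyclohex-2-en-1-yl]-3-methylpenta-2,4-dien-1-yl]triphenylphosphonium bromide
Conditions: PPh3·HBr (1.05 equiv), CH2Cl2, 0 °C → rt; crystallisation from CH2Cl2/Et2O
Reagents that add atoms: triphenylphosphine hydrobromide [Br-].c1ccccc1[PH+](c1ccccc1)c1ccccc1
Why: SN1-type allylic substitution with transposition, in which the tertiary bis-allylic alcohol ionises far faster than the secondary ring alcohol, phosphine bonds to the unhindered terminus C11', and the (9'E) salt is purified by crystallisation.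

Step 12
Reactants: 20 phosphonium salt; 21 (2E,4E,6E)-2,7-dimethylocta-2,4,6-trienedial
Product: 23 (2E,4E,6E,8E,10E,12E)-13-[(1R,4R)-4-hydroxy-2,6,6-trimethylcyclohex-2-en-1-yl]-2,7,11-trimethyltrideca-2,4,6,8,10,12-hexaenal, via phosphorus ylide 22 (not isolated)
Conditions: 21 (2 equiv), NaOMe, CH2Cl2/MeOH, −10 °C → rt; then EtOAc, reflux, dark; crystallisation
Reagents that add atoms: none
Why: Wittig olefination of one aldehyde group of the symmetrical dialdehyde, used in excess, forms C11'=C12', and any Z isomer of this unhindered disubstituted bond should equilibrate to E on heating.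

Step 13
Reactants: 24 diiodomethane
Product: 26 tributyl(diiodomethyl)stannane, via diiodomethyllithium 25 (not isolated)
Conditions: LiN(i-Pr)2, THF, −78 °C; Bu3SnCl, −78 °C → rt
Reagents that add atoms: tributyltin chloride CCCC[Sn](Cl)(CCCC)CCCC
Why: Deprotonation of diiodomethane gives the carbenoid 25, which persists at low temperature and is stannylated at carbon by substitution at tin.

Step 14
Reactants: 23 hexaenal; 26 tributyl(diiodomethyl)stannane
Product: 28 (1R,4R)-3,5,5-trimethyl-4-[(1E,3E,5E,7E,9E,11E,13E)-3,7,12-trimethyl-14-(tributylstannyl)tetradeca-1,3,5,7,9,11,13-heptaen-1-yl]cyclohex-2-en-1-ol, via geminal dichromium reagent 27 (not isolated)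
Conditions: CrCl2 (8 equiv), 26 (2 equiv), DMF/THF, rt, dark
Reagents that add atoms: none
Why: In this Takai-type olefination divalent chromium turns 26 into 27, which adds to the aldehyde and eliminates to give the (E)-alkenylstannane containing C11, and the reagent tolerates the free hydroxyl group.

**Union**

Step 15
Reactants: 15 (E)-β-iodoenone; 28 heptaenylstannane
Product: 29 (3R,3'R,6'R)-3,3'-dihydroxy-8-oxo-7,8-dihydro-β,ε-caroten-19-yl (2E)-oct-2-enoate (CNP0344057.1)
Conditions: 15 (1.1 equiv), Pd2(dba)3·CHCl3 (2.5 mol %), AsPh3 (20 mol %), NMP, rt, argon, dark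
Reagents that add atoms: none
Why: Stille coupling: zerovalent palladium inserts into the C10–iodine bond of 15, which the C8 ketone activates as a vinylogous acyl iodide, C11 is transferred from tin in a transmetalation that the weakly bound AsPh3 speeds up, and reductive elimination forms C10–C11. The closest known reaction type is the alkenyl iodide–alkenylstannane coupling used to assemble retinoid and carotenoid polyenes. No ring is closed and no stereocentre is created; geometry is what is transferred, since all three elementary steps run with retention, so C9=C10 (C11 cis to C19, trans to C8) comes from 15 and (11E) from 28. The selectivity needed is insertion into the alkenyl iodide in preference to ionisation of the allylic C19 octenoate, and it is secured by the much faster reaction of the β-iodoenone, the poor donor ligand and a small excess of 15 that keeps palladium in its divalent resting state. The medium is neutral, so the base-sensitive 8-oxo-19-acyloxy unit, the C7 methylene between ring A and the ketone, the acid-sensitive allylic C3' alcohol of ring B and both free hydroxyl groups should survive, and no deprotection follows the union.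

**Compound list**

1 | (4R,6R)-4-hydroxy-2,2,6-trimethylcyclohexan-1-one (actinol) | O=C1[C@H](C)C[C@@H](O)CC1(C)C | starting material
2 | (4R,6R)-2,2,6-trimethyl-4-(triethylsilyloxy)cyclohexan-1-one | O=C1[C@H](C)C[C@@H](O[Si](CC)(CC)CC)CC1(C)C | intermediate
3 | lithium (4R)-2,6,6-trimethyl-4-(triethylsilyloxy)cyclohex-1-en-1-olate | [Li]OC1=C(C)C[C@@H](O[Si](CC)(CC)CC)CC1(C)C | intermediate
4 | (4R)-2,6,6-trimethyl-4-(triethylsilyloxy)cyclohex-1-en-1-yl trifluoromethanesulfonate | O=S(=O)(OC1=C(C)C[C@@H](O[Si](CC)(CC)CC)CC1(C)C)C(F)(F)F | intermediate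
5 | (E)-2-(2-ethoxyethenyl)-4,4,5,5-tetramethyl-1,3,2-dioxaborolane | CCO/C=C/B1OC(C)(C)C(C)(C)O1 | starting material
6 | {[(1R)-4-[(E)-2-ethoxyethenyl]-3,5,5-trimethylcyclohex-3-en-1-yl]oxy}triethylsilane | CCO/C=C/C1=C(C)C[C@@H](O[Si](CC)(CC)CC)CC1(C)C | intermediate
7 | 2-[(4R)-4-hydroxy-2,6,6-trimethylcyclohex-1-en-1-yl]acetaldehyde | O=CCC1=C(C)C[C@@H](O)CC1(C)C | intermediate
8 | methyl propiolate | C#CC(=O)OC | starting material
9 | iodomagnesium 3-iodo-1-methoxypropa-1,2-dien-1-olate | COC(O[Mg]I)=C=CI | intermediate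
10 | methyl (2Z)-2-{1-hydroxy-2-[(4R)-4-hydroxy-2,6,6-trimethylcyclohex-1-en-1-yl]ethyl}-3-iodoprop-2-enoate (both C8 epimers) | COC(=O)/C(=C\I)C(O)CC1=C(C)C[C@@H](O)CC1(C)C | intermediate
11 | (2E)-4-[(4R)-4-hydroxy-2,6,6-trimethylcyclohex-1-en-1-yl]-2-(iodomethylidene)butane-1,3-diol (both C8 epimers) | OC/C(=C\I)C(O)CC1=C(C)C[C@@H](O)CC1(C)C | intermediate
12 | (E)-oct-2-enoic acid | CCCCC/C=C/C(=O)O | starting material
13 | O-[(E)-oct-2-enoyl]-N,N'-dicyclohexylisourea | CCCCC/C=C/C(=O)OC(=NC1CCCCC1)NC1CCCCC1 | intermediate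
14 | (2E)-3-hydroxy-4-[(4R)-4-hydroxy-2,6,6-trimethylcyclohex-1-en-1-yl]-2-(iodomethylidene)butyl (2E)-oct-2-enoate (both C8 epimers) | CCCCC/C=C/C(=O)OC/C(=C\I)C(O)CC1=C(C)C[C@@H](O)CC1(C)C | intermediate
15 | (2E)-4-[(4R)-4-hydroxy-2,6,6-trimethylcyclohex-1-en-1-yl]-2-(iodomethylidene)-3-oxobutyl (2E)-oct-2-enoate | CCCCC/C=C/C(=O)OC/C(=C\I)C(=O)CC1=C(C)C[C@@H](O)CC1(C)C | intermediate
16 | (R)-α-ionone | CC(=O)/C=C/[C@H]1C(C)=CCCC1(C)C | starting material
17 | (1E)-3-methyl-1-[(1R)-2,6,6-trimethylcyclohex-2-en-1-yl]penta-1,4-dien-3-ol (both C9' epimers) | C=CC(C)(O)/C=C/[C@H]1C(C)=CCCC1(C)C | intermediate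
18 | (4R)-4-[(1E)-3-hydroxy-3-methylpenta-1,4-dien-1-yl]-3,5,5-trimethylcyclohex-2-en-1-one (both C9' epimers) | C=CC(C)(O)/C=C/[C@H]1C(C)=CC(=O)CC1(C)C | intermediate
19 | (1R,4R)-4-[(1E)-3-hydroxy-3-methylpenta-1,4-dien-1-yl]-3,5,5-trimethylcyclohex-2-en-1-ol (both C9' epimers) | C=CC(C)(O)/C=C/[C@H]1C(C)=C[C@H](O)CC1(C)C | intermediate
20 | [(2E,4E)-5-[(1R,4R)-4-hydroxy-2,6,6-trimethylcyclohex-2-en-1-yl]-3-methylpenta-2,4-dien-1-yl]triphenylphosphonium bromide | c1ccccc1[P+](c1ccccc1)(c1ccccc1)C/C=C(C)/C=C/[C@H]1C(C)=C[C@H](O)CC1(C)C.[Br-] | intermediate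
21 | (2E,4E,6E)-2,7-dimethylocta-2,4,6-trienedial | O=C/C(C)=C/C=C/C=C(C)/C=O | starting material
22 | ylide of 20 | c1ccccc1P(c1ccccc1)(c1ccccc1)=C/C=C(C)/C=C/[C@H]1C(C)=C[C@H](O)CC1(C)C | intermediate
23 | (2E,4E,6E,8E,10E,12E)-13-[(1R,4R)-4-hydroxy-2,6,6-trimethylcyclohex-2-en-1-yl]-2,7,11-trimethyltrideca-2,4,6,8,10,12-hexaenal | O=C/C(C)=C/C=C/C=C(C)/C=C/C=C(C)/C=C/[C@H]1C(C)=C[C@H](O)CC1(C)C | intermediate
24 | diiodomethane | ICI | starting material
25 | diiodomethyllithium | [Li]C(I)I | intermediate
26 | tributyl(diiodomethyl)stannane | CCCC[Sn](CCCC)(CCCC)C(I)I | intermediate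
27 | [(tributylstannyl)methanediyl]bis(dichlorochromium) | CCCC[Sn](CCCC)(CCCC)C([Cr](Cl)Cl)[Cr](Cl)Cl | intermediate
28 | (1R,4R)-3,5,5-trimethyl-4-[(1E,3E,5E,7E,9E,11E,13E)-3,7,12-trimethyl-14-(tributylstannyl)tetradeca-1,3,5,7,9,11,13-heptaen-1-yl]cyclohex-2-en-1-ol | CCCC[Sn](CCCC)(CCCC)/C=C/C(C)=C/C=C/C=C(C)/C=C/C=C(C)/C=C/[C@H]1C(C)=C[C@H](O)CC1(C)C | intermediate
29 | (3R,3'R,6'R)-3,3'-dihydroxy-8-oxo-7,8-dihydro-β,ε-caroten-19-yl (2E)-oct-2-enoate | CCCCC/C=C/C(=O)OC\C(=C/C=C/C(C)=C/C=C/C=C(C)/C=C/C=C(C)/C=C/[C@H]1C(C)=C[C@H](O)CC1(C)C)C(=O)CC1=C(C)C[C@@H](O)CC1(C)C | target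

Total step count: 15. Longest linear sequence: 8 steps (steps 1–7, then step 15, from 1). The stannane branch from 16 has 7 steps (8–12, 14, 15).

**Steps most likely to fail**

Step 15.
- What may go wrong: protodestannylation or homocoupling of the long stannane, slow transmetalation that leaves zerovalent palladium free to ionise the allylic octenoate, and erosion of alkene geometry.
- Fallback: it sets out from 23 and 15 and comes back at 29. Aldehyde 23 is homologated with the Ohira–Bestmann reagent (K2CO3, MeOH) to the tin-free terminal hexaenyne F1. Sonogashira coupling of F1 with 15 (Pd(PPh3)2Cl2, CuI, i-Pr2NEt, THF, rt) forms the same C10–C11 bond through a fast copper acetylide transfer and gives the 11,12-didehydro compound F2. Semireduction of the conjugated alkyne with zinc activated by Cu(OAc)2 and AgNO3 in aqueous methanol gives the (11Z) isomer F3. Its hindered cis bond (C10–H against the C13 methyl group) should isomerise on heating in EtOAc in the dark to 29.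

Step 14.
- What may go wrong: reductive dimerisation of the long polyenal by divalent chromium, incomplete E selectivity, and loss of tin during purification of a heptaene.
- Fallback: it sets out from 21 and comes back at 28. The order of steps 12 and 14 is inverted. The chromium olefination with 26 is run on the small, robust dialdehyde 21 (in excess) and gives the stannyl tetraenal F4. Wittig olefination of F4 with the salt 20 (NaOMe, CH2Cl2/MeOH) then builds the heptaene 28 in its last step.

Step 9.
- What may go wrong: hydrogen abstraction at C6' with loss of configuration, oxidative degradation of the tertiary bis-allylic alcohol, and radical attack on the vinyl group.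
- Fallback: it sets out from 16 and comes back at 19. Ketone 16 is masked first as the ethylene ketal F5 (ethylene glycol, HC(OEt)3, pyridinium p-toluenesulfonate), so the oxidation substrate has neither the carbinol nor the vinyl group. Allylic oxidation under the conditions of step 9 gives the oxo ketal F6. K[HB(s-Bu)3] gives the trans hydroxy ketal F7. Mild hydrolysis (pyridinium p-toluenesulfonate, aqueous acetone) gives (3R,6R)-3-hydroxy-α-ionone F8, and two equivalents of vinylmagnesium bromide give 19.

**Further compounds**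

F1 | step 15 | (1R,4R)-3,5,5-trimethyl-4-[(1E,3E,5E,7E,9E,11E)-3,7,12-trimethyltetradeca-1,3,5,7,9,11-hexaen-13-yn-1-yl]cyclohex-2-en-1-ol | C#C/C(C)=C/C=C/C=C(C)/C=C/C=C(C)/C=C/[C@H]1C(C)=C[C@H](O)CC1(C)C
F2 | step 15 | 11,12-didehydro analogue of 29 | CCCCC/C=C/C(=O)OC\C(=C/C#C/C(C)=C/C=C/C=C(C)/C=C/C=C(C)/C=C/[C@H]1C(C)=C[C@H](O)CC1(C)C)C(=O)CC1=C(C)C[C@@H](O)CC1(C)C
F3 | step 15 | (11Z) isomer of 29 | CCCCC/C=C/C(=O)OC\C(=C/C=C\C(C)=C\C=C\C=C(C)\C=C\C=C(C)\C=C\[C@H]1C(C)=C[C@H](O)CC1(C)C)C(=O)CC1=C(C)C[C@@H](O)CC1(C)C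
F4 | step 14 | (2E,4E,6E,8E)-2,7-dimethyl-9-(tributylstannyl)nona-2,4,6,8-tetraenal | CCCC[Sn](CCCC)(CCCC)/C=C/C(C)=C/C=C/C=C(C)/C=O
F5 | step 9 | 2-methyl-2-{(E)-2-[(1R)-2,6,6-trimethylcyclohex-2-en-1-yl]ethenyl}-1,3-dioxolane | CC1(OCCO1)/C=C/[C@H]1C(C)=CCCC1(C)C
F6 | step 9 | (4R)-3,5,5-trimethyl-4-[(E)-2-(2-methyl-1,3-dioxolan-2-yl)ethenyl]cyclohex-2-en-1-one | CC1(OCCO1)/C=C/[C@H]1C(C)=CC(=O)CC1(C)C
F7 | step 9 | (1R,4R)-3,5,5-trimethyl-4-[(E)-2-(2-methyl-1,3-dioxolan-2-yl)ethenyl]cyclohex-2-en-1-ol | CC1(OCCO1)/C=C/[C@H]1C(C)=C[C@H](O)CC1(C)C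
F8 | step 9 | (3R,6R)-3-hydroxy-α-ionone | CC(=O)/C=C/[C@H]1C(C)=C[C@H](O)CC1(C)C
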